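## Retrosynthetic overview

1. Target ⇐ global O‑demethylation of its (2S,3S) pentamethyl ether; all oxygens are carried as methyl ethers from cheap methoxyarenes.
2. Pentamethyl ether ⇐ one thermal operation on a 3‑(homopropargyloxy)‑6‑styryl‑1,2‑diazine: intramolecular inverse‑electron‑demand Diels–Alder reaction, then loss of N2. This builds benzene ring B and dihydrofuran ring C together (bonds C7a–C3a and C4–C5).
3. Diazine ether ⇐ SNAr of an anti‑(1S,2R) homopropargylic alcohol on 3‑chloro‑6‑styrylpyridazine (Heck product of 3,6‑dichloropyridazine and 3,5‑dimethoxystyrene).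
4. Alcohol ⇐ chiral‑phosphoric‑acid allenylboration of 4‑methoxybenzaldehyde with a racemic γ‑aryl allenylboronate (two steps from 3,5‑dimethoxybenzaldehyde). Both stereocentres (later C2 and C3) are set here, before any ring exists.
5. Ring order: aryl rings A, D and E are bought; rings B and C form simultaneously in the penultimate step; no ring is formed afterwards.

Assumption: numbers are given to every compound that contributes atoms to a product, while catalysts, ligands, bases and solvents carry none; 4, 5 and 7 are racemic; the (S)‑antipode of the phosphoric acid is taken as the one that delivers Si‑face attack on the aldehyde, and the (R)‑acid is used instead if the first run shows the opposite sense.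

## Route

Step 1
Reactants: 1 3,5‑dimethoxybenzaldehyde; 2 ethynylmagnesium bromide; 3 methyl chloroformate
Product: 5 (±)‑1‑(3,5‑dimethoxyphenyl)prop‑2‑yn‑1‑yl methyl carbonate, via bromomagnesium alkoxide 4 (not isolated)
Conditions: 2 (1.2 equiv), THF, 0 °C, 1 h; then 3 (1.5 equiv), 0 °C → rt
Reagents that add atoms: ethynylmagnesium bromide C#C[Mg]Br; methyl chloroformate COC(=O)Cl
Why: Grignard 1,2‑addition of the acetylide to the aldehyde followed by O‑acylation of the magnesium alkoxide in the same flask gives the propargylic carbonate directly; the carbinol centre is racemic and is erased in step 2.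

Step 2
Reactants: 5 (±)‑1‑(3,5‑dimethoxyphenyl)prop‑2‑yn‑1‑yl methyl carbonate; 6 bis(pinacolato)diboron
Product: 7 (±)‑2‑[3‑(3,5‑dimethoxyphenyl)propa‑1,2‑dien‑1‑yl]‑4,4,5,5‑tetramethyl‑1,3,2‑dioxaborolane
Conditions: CuCl (5 mol %), 4,5‑bis(diphenylphosphino)‑9,9‑dimethylxanthene (5 mol %), KOC(CH3)3 (10 mol %), 6 (1.2 equiv), THF, rt
Reagents that add atoms: bis(pinacolato)diboron CC1(C)OB(OC1(C)C)B1OC(C)(C)C(C)(C)O1
Why: Copper‑catalysed SN2' borylation of a propargylic carbonate: the monovalent copper–boryl species delivers boron to the terminal alkyne carbon and β‑oxygen elimination expels methyl carbonate (CO2 plus methoxide, which regenerates the copper alkoxide), giving the allenylboronate regiospecifically with a racemic axis.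

Step 3
Reactants: 7 (±)‑2‑[3‑(3,5‑dimethoxyphenyl)propa‑1,2‑dien‑1‑yl]‑4,4,5,5‑tetramethyl‑1,3,2‑dioxaborolane; 8 4‑methoxybenzaldehyde
Product: 10 (1S,2R)‑2‑(3,5‑dimethoxyphenyl)‑1‑(4‑methoxyphenyl)but‑3‑yn‑1‑ol, via O‑pinacolboryl adduct 9 (not isolated)
Conditions: (S)‑3,3'‑bis(2,4,6‑triisopropylphenyl)‑1,1'‑binaphthyl‑2,2'‑diyl hydrogen phosphate (10 mol %), 7 (2.8 equiv), 4 Å MS, toluene, −30 °C, 48 h; aq. NaHCO3; chromatography (removes the minor syn isomer)
Reagents that add atoms: none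
Why: Chiral‑phosphoric‑acid‑catalysed allenylboration (SE2' propargylation through a closed chair‑like six‑membered transition state) with kinetic resolution of the racemic allenylboronate: the acid‑bound boronate attacks only the Si face of 8 and only its matched axial enantiomer reacts fast, with the aldehyde aryl pseudo‑equatorial, so the anti‑(1S,2R) alcohol forms and both stereocentres (the later C2 and C3) are set together.

Step 4
Reactants: 11 3,6‑dichloropyridazine; 12 3,5‑dimethoxystyrene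
Product: 13 3‑chloro‑6‑[(E)‑2‑(3,5‑dimethoxyphenyl)ethenyl]pyridazine
Conditions: Pd2(dba)3 (dba = dibenzylideneacetone, 1.5 mol %), P(t‑Bu)3·HBF4 (6 mol %), N,N‑dicyclohexylmethylamine (1.2 equiv), 11 (2.5 equiv), 1,4‑dioxane, 80 °C
Reagents that add atoms: none
Why: Mizoroki–Heck reaction: zerovalent palladium inserts into the activated C–Cl bond of the electron‑poor diazine, syn‑carbopalladation of the styrene and syn‑β‑hydride elimination give the E‑alkene, and the excess of 11 keeps the coupling at the mono stage.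

Step 5
Reactants: 10 (1S,2R)‑2‑(3,5‑dimethoxyphenyl)‑1‑(4‑methoxyphenyl)but‑3‑yn‑1‑ol; 13 3‑chloro‑6‑[(E)‑2‑(3,5‑dimethoxyphenyl)ethenyl]pyridazine
Product: 15 3‑{[(1S,2R)‑2‑(3,5‑dimethoxyphenyl)‑1‑(4‑methoxyphenyl)but‑3‑yn‑1‑yl]oxy}‑6‑[(E)‑2‑(3,5‑dimethoxyphenyl)ethenyl]pyridazine, via sodium alkoxide 14 (not isolated)
Conditions: NaH (1.05 equiv), THF, 0 °C, 20 min; then 13 (1.1 equiv), 0 → 40 °C
Reagents that add atoms: none
Why: Nucleophilic aromatic substitution (addition–elimination) of the alkoxide at the chlorine‑bearing diazine carbon, which is activated by the adjacent ring nitrogen; the carbinol C–O bond is not broken, so (1S) is retained, and one equivalent of base at low temperature leaves the propargylic C–H of the (2R) centre untouched.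

Step 6
Reactants: 15 3‑{[(1S,2R)‑2‑(3,5‑dimethoxyphenyl)‑1‑(4‑methoxyphenyl)but‑3‑yn‑1‑yl]oxy}‑6‑[(E)‑2‑(3,5‑dimethoxyphenyl)ethenyl]pyridazine
Product: 17 (2S,3S)‑3‑(3,5‑dimethoxyphenyl)‑5‑[(E)‑2‑(3,5‑dimethoxyphenyl)ethenyl]‑2‑(4‑methoxyphenyl)‑2,3‑dihydro‑1‑benzofuran, via bridged diazene cycloadduct 16 (not isolated)
Conditions: 1,2‑dichlorobenzene (0.01 M), 2,6‑di‑tert‑butyl‑4‑methylphenol (10 mol %), argon, sealed tube, 190 °C, 24 h
Reagents that add atoms: none
Why: Intramolecular inverse‑electron‑demand Diels–Alder reaction of the 1,2‑diazine (C3 and C6 as diene termini) with the tethered terminal alkyne, followed by retro‑Diels–Alder loss of N2, creates benzene ring B and dihydrofuran ring C in the same operation with regiochemistry fixed by the three‑atom tether (oxygen‑bearing diazine carbon → C7a, styryl‑bearing carbon → C5, alkyne CH → C4); both stereocentres sit on the tether, take no part in the bond changes and are carried over unchanged in space as trans‑(2S,3S), the former (2R) descriptor becoming (3S) only because the alkyne carbon gains CIP rank on becoming C3a.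

Step 7
Reactants: 17 (2S,3S)‑3‑(3,5‑dimethoxyphenyl)‑5‑[(E)‑2‑(3,5‑dimethoxyphenyl)ethenyl]‑2‑(4‑methoxyphenyl)‑2,3‑dihydro‑1‑benzofuran
Product: 18 (2S,3S)‑trans‑δ‑viniferin
Conditions: BBr3 (12 equiv), CH2Cl2, −78 °C → rt; then ice‑water
Reagents that add atoms: none
Why: Lewis‑acid aryl methyl ether cleavage (BBr3 coordinates each methoxy oxygen and bromide removes the methyl group by SN2), which does not touch C3; any reversible opening of the benzylic C2–O bond recloses to the more stable trans isomer dictated by C3, so the (2S,3S) configuration is kept.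

## Compound list

1 | 3,5‑dimethoxybenzaldehyde | COc1cc(C=O)cc(OC)c1 | starting material
2 | ethynylmagnesium bromide | C#C[Mg]Br | starting material
3 | methyl chloroformate | COC(=O)Cl | starting material
4 | bromomagnesium (±)‑1‑(3,5‑dimethoxyphenyl)prop‑2‑yn‑1‑olate | C#CC(O[Mg]Br)c1cc(OC)cc(OC)c1 | intermediate
5 | (±)‑1‑(3,5‑dimethoxyphenyl)prop‑2‑yn‑1‑yl methyl carbonate | COC(=O)OC(C#C)c1cc(OC)cc(OC)c1 | intermediate
6 | bis(pinacolato)diboron | CC1(C)OB(OC1(C)C)B1OC(C)(C)C(C)(C)O1 | starting material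
7 | (±)‑2‑[3‑(3,5‑dimethoxyphenyl)propa‑1,2‑dien‑1‑yl]‑4,4,5,5‑tetramethyl‑1,3,2‑dioxaborolane | COc1cc(C=C=CB2OC(C)(C)C(C)(C)O2)cc(OC)c1 | intermediate
8 | 4‑methoxybenzaldehyde | COc1ccc(C=O)cc1 | starting material
9 | 2‑{[(1S,2R)‑2‑(3,5‑dimethoxyphenyl)‑1‑(4‑methoxyphenyl)but‑3‑yn‑1‑yl]oxy}‑4,4,5,5‑tetramethyl‑1,3,2‑dioxaborolane | COc1ccc(cc1)[C@@H](OB1OC(C)(C)C(C)(C)O1)[C@H](C#C)c1cc(OC)cc(OC)c1 | intermediate
10 | (1S,2R)‑2‑(3,5‑dimethoxyphenyl)‑1‑(4‑methoxyphenyl)but‑3‑yn‑1‑ol | COc1ccc(cc1)[C@@H](O)[C@H](C#C)c1cc(OC)cc(OC)c1 | intermediate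
11 | 3,6‑dichloropyridazine | Clc1ccc(Cl)nn1 | starting material
12 | 3,5‑dimethoxystyrene (1‑ethenyl‑3,5‑dimethoxybenzene) | C=Cc1cc(OC)cc(OC)c1 | starting material
13 | 3‑chloro‑6‑[(E)‑2‑(3,5‑dimethoxyphenyl)ethenyl]pyridazine | COc1cc(/C=C/c2ccc(Cl)nn2)cc(OC)c1 | intermediate
14 | sodium (1S,2R)‑2‑(3,5‑dimethoxyphenyl)‑1‑(4‑methoxyphenyl)but‑3‑yn‑1‑olate | COc1ccc(cc1)[C@@H]([O-])[C@H](C#C)c1cc(OC)cc(OC)c1.[Na+] | intermediate
15 | 3‑{[(1S,2R)‑2‑(3,5‑dimethoxyphenyl)‑1‑(4‑methoxyphenyl)but‑3‑yn‑1‑yl]oxy}‑6‑[(E)‑2‑(3,5‑dimethoxyphenyl)ethenyl]pyridazine | COc1ccc(cc1)[C@@H](Oc1ccc(/C=C/c2cc(OC)cc(OC)c2)nn1)[C@H](C#C)c1cc(OC)cc(OC)c1 | intermediate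
16 | Diels–Alder adduct: 2,3‑diazabicyclo[2.2.2]octa‑2,5,7‑triene with a fused dihydrofuran; one bridgehead carries the ring oxygen, the other the (E)‑3,5‑dimethoxystyryl group; dihydrofuran centres as in 17; bridgeheads either facial isomer, both collapse to 17 | [C@H]1(c2ccc(OC)cc2)OC23N=NC(/C=C/c4cc(OC)cc(OC)c4)(C=C2)C=C3[C@@H]1c1cc(OC)cc(OC)c1 | intermediate
17 | (2S,3S)‑3‑(3,5‑dimethoxyphenyl)‑5‑[(E)‑2‑(3,5‑dimethoxyphenyl)ethenyl]‑2‑(4‑methoxyphenyl)‑2,3‑dihydro‑1‑benzofuran | COc1ccc([C@H]2Oc3ccc(/C=C/c4cc(OC)cc(OC)c4)cc3[C@@H]2c2cc(OC)cc(OC)c2)cc1 | intermediate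
18 | (2S,3S)‑trans‑δ‑viniferin | Oc1ccc([C@H]2Oc3ccc(/C=C/c4cc(O)cc(O)c4)cc3[C@@H]2c2cc(O)cc(O)c2)cc1 | target

## Step count and risks

Total step count: 7 (steps 1–7). Longest linear sequence: 6 (steps 1, 2, 3, 5, 6, 7); step 4 is the one‑step side branch.

The three steps most likely to fail are steps 3, 5 and 6; step 6 is the riskiest.

**Step 3.** The kinetic resolution may give insufficient ee or anti:syn ratio when the allene carries an aryl group. The syn isomer has the wrong configuration at the later C3, so it cannot be carried on. The fallback replaces catalyst control by chirality transfer and sets out from 1.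
- Addition of 2 with aqueous quench gives racemic 1‑(3,5‑dimethoxyphenyl)prop‑2‑yn‑1‑ol F1.
- MnO2 (CH2Cl2, rt) gives 1‑(3,5‑dimethoxyphenyl)prop‑2‑yn‑1‑one F2.
- Corey–Bakshi–Shibata reduction with (R)‑1‑methyl‑3,3‑diphenyl‑tetrahydro‑1H,3H‑pyrrolo[1,2‑c][1,3,2]oxazaborole and BH3·SMe2 (THF, −30 °C; aryl as the large group, ethynyl as the small one) gives (S)‑1‑(3,5‑dimethoxyphenyl)prop‑2‑yn‑1‑ol F3.
- Methyl chloroformate and pyridine give (S)‑1‑(3,5‑dimethoxyphenyl)prop‑2‑yn‑1‑yl methyl carbonate F4.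
- The copper‑catalysed borylation of step 2 runs anti‑SN2' and gives (aS)‑2‑[3‑(3,5‑dimethoxyphenyl)propa‑1,2‑dien‑1‑yl]‑4,4,5,5‑tetramethyl‑1,3,2‑dioxaborolane F5.
- Uncatalysed addition of F5 to 8 (toluene, rt) through the same closed transition state is suprafacial, so the axis becomes the (2R) centre with anti selectivity. This gives 9 and, after work‑up, 10, where the route is rejoined.
- Any syn isomer formed on this path has the correct (2R) centre and is corrected at C2 in step 7.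

**Step 5.** The sodium alkoxide may isomerise the 3‑aryl‑1‑alkyne to the allene, or react too slowly with the styryl‑deactivated chlorodiazine. The fallback changes the electrophile so that the substitution runs far below the temperature at which the alkoxide attacks the propargylic C–H; it sets out from 13.
- Halogen exchange with anhydrous (CH3)4NF (DMF, rt) gives 3‑fluoro‑6‑[(E)‑2‑(3,5‑dimethoxyphenyl)ethenyl]pyridazine F6.
- The potassium alkoxide of 10 (KN(SiMe3)2, THF, −78 °C) displaces fluoride from F6 at −78 → −30 °C and gives 15, where the route is rejoined.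

**Step 6.** The styryl‑substituted diazine may need temperatures at which syn‑elimination of the pyridazinyl ether (to the pyridazinone and an enyne) or ionisation of the 4‑methoxybenzylic C–O bond competes. The fallback runs the cycloaddition on the more electron‑poor 6‑chlorodiazine before the stilbene is present and attaches the styryl arm last; it sets out from 10 and 11.
- NaH and 11 (THF, −20 → 0 °C) give 3‑chloro‑6‑{[(1S,2R)‑2‑(3,5‑dimethoxyphenyl)‑1‑(4‑methoxyphenyl)but‑3‑yn‑1‑yl]oxy}pyridazine F7.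
- Heating (1,2‑dichlorobenzene, 150–170 °C) takes F7 through the chloro‑substituted bridged diazene cycloadduct F8 to (2S,3S)‑5‑chloro‑3‑(3,5‑dimethoxyphenyl)‑2‑(4‑methoxyphenyl)‑2,3‑dihydro‑1‑benzofuran F9.
- Heck coupling of the aryl chloride F9 with 12 (Pd2(dba)3, P(t‑Bu)3·HBF4, N,N‑dicyclohexylmethylamine, 1,4‑dioxane, 110 °C) returns to 17.

## Further compounds

F1 | step 3 | (±)‑1‑(3,5‑dimethoxyphenyl)prop‑2‑yn‑1‑ol | C#CC(O)c1cc(OC)cc(OC)c1
F2 | step 3 | 1‑(3,5‑dimethoxyphenyl)prop‑2‑yn‑1‑one | C#CC(=O)c1cc(OC)cc(OC)c1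
F3 | step 3 | (S)‑1‑(3,5‑dimethoxyphenyl)prop‑2‑yn‑1‑ol | O[C@@H](C#C)c1cc(OC)cc(OC)c1
F4 | step 3 | (S)‑1‑(3,5‑dimethoxyphenyl)prop‑2‑yn‑1‑yl methyl carbonate | COC(=O)O[C@@H](C#C)c1cc(OC)cc(OC)c1
F5 | step 3 | (aS)‑2‑[3‑(3,5‑dimethoxyphenyl)propa‑1,2‑dien‑1‑yl]‑4,4,5,5‑tetramethyl‑1,3,2‑dioxaborolane | CC1(C)OB(OC1(C)C)C([H])=[C@@]=C([H])c1cc(OC)cc(OC)c1
F6 | step 5 | 3‑fluoro‑6‑[(E)‑2‑(3,5‑dimethoxyphenyl)ethenyl]pyridazine | COc1cc(/C=C/c2ccc(F)nn2)cc(OC)c1
F7 | step 6 | 3‑chloro‑6‑{[(1S,2R)‑2‑(3,5‑dimethoxyphenyl)‑1‑(4‑methoxyphenyl)but‑3‑yn‑1‑yl]oxy}pyridazine | COc1ccc(cc1)[C@@H](Oc1ccc(Cl)nn1)[C@H](C#C)c1cc(OC)cc(OC)c1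
F8 | step 6 | chloro‑substituted bridged diazene cycloadduct (2,3‑diazabicyclo[2.2.2]octa‑2,5,7‑triene with fused dihydrofuran; bridgeheads either facial isomer) | [C@H]1(c2ccc(OC)cc2)OC23N=NC(Cl)(C=C2)C=C3[C@@H]1c1cc(OC)cc(OC)c1
F9 | step 6 | (2S,3S)‑5‑chloro‑3‑(3,5‑dimethoxyphenyl)‑2‑(4‑methoxyphenyl)‑2,3‑dihydro‑1‑benzofuran | COc1ccc([C@H]2Oc3ccc(Cl)cc3[C@@H]2c2cc(OC)cc(OC)c2)cc1
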